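We hold no rate constant and no acid constant for this flask, so we look for a number that does without them: how far the electrophile gets, not how fast.

| flask | electrophile | nucleophile | buffer base | buffer acid | remark | time |
|---|---|---|---|---|---|---|
| south-east | 20 mM | 26 mM | 10 mM | 6 mM | the very flask that is asked about, followed so far |  |
| north-west | 30 mM | 26 mM | 10 mM | 6 mM | run made earlier |  |
| flask | 20 mM | 26.0 mM | 10.0 mM | 6.00 mM |  | 3.0 h |

| run | time / min | electrophile / % | target / % |
|---|---|---|---|
| south-east | 4.00 | 82.1 | 17.2 |
| south-east | 8.00 | 72.5 | 26.6 |
| south-east | 15.0 | 62.1 | 36.5 |
| south-east | 30.0 | 55.2 | 42.5 |
| south-east | 50.0 | 51.0 | 42.9 |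
| north-west | 6.00 | 79.6 | 19.6 |
| north-west | 20.0 | 69.0 | 29.5 |
| north-west | 30.0 | 68.2 | 30.2 |
| north-west | 50.0 | 66.6 | 29.1 |
| north-west | 80.0 | 66.8 | 27.5 |

(each reading ± 0.5 percentage points)

- the numbers in the tables scatter by 0.5 percentage points (one standard deviation)
- a reading or a percentage of target counts all its forms, free or not
- the earlier runs do not show the pH; that part of a forecast is a guess

- part of the electrophile that has reacted at 3.0 h
- pH of the solution at 3.0 h

The first way is to read it. The south-east run, which is the asked flask followed so far, has lost 9.80 mM of electrophile at 50.0 min, and the north-west run, charged with more electrophile, has lost 9.96 mM at 80.0 min, so the two losses stand close together, though the south-east readings were still falling at their last time.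

The second way uses the charges, on our own supposition that the nucleophile is the stronger base. It then takes the proton of the buffer acid at once, which leaves 20.0 mM free, and each coupling spends one nucleophile and frees one acid, which protonates a second nucleophile. The free nucleophile therefore pays for 10.0 mM of couplings, and this amount, half of what the buffer acid left free, we call the nucleophile budget. It comes from charges and the loss from readings, so their agreement is a real check, but the buffer base charge of 10.0 mM matches as well, and these runs, which share it, do not part the two.

The south-east run passed half of the budget by 8.00 min, far sooner than 3.0 h, so we take the asked flask to its budget, 50.0 % reacted. Going round once more, our supposition puts the buffer base near 16.0 mM, and any buffer acid re-formed spares nucleophile, so we expect slightly more than the budget and a pH above the buffer's midpoint, whose value we cannot name.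

The forecast gives 51 % and pH 5, holding that “the buffer is about 16 mM acid with almost no base left”, which is the opposite of our buffer. The flask gives 50.9 % and pH 7.39.

    electrophile + nucleophile → acid + target + leaving group (k = 179 /M/h)
    protonated nucleophile ⇌ nucleophile + acid, settled at all times (K = 1.00 × 10⁻¹⁰ M)
    buffer acid ⇌ buffer base + acid, settled at all times (K = 1.60 × 10⁻⁶ M)
    crystals ⇌ target, rate k4*(cs4 - [target]) while solid is left; crystals form when [target] > cs4 (solubility = 6.80 mM, k = 54.4 /h)
    2 electrophile → homo dimer (k = 0.0110 /M/h)
    target ⇌ isomer of the product (K = 1.10, k = 0.268 /h)

At 3.00 h in the asked flask the free nucleophile, here the limiting reagent although more nucleophile than electrophile was charged, stands at 0.148 % of its charge beside 15.8 mM protonated, and the buffer base at 156 % of its own charge. Counting the remaining free nucleophile and the re-formed buffer acid moves the budget of the asked flask to 10.2 mM, against 10.2 mM of leaving group. A neighbour flask charged with 1.5 mM of buffer acid, its buffer base unchanged, has a budget of 12.2 mM, or 61.2 % of the electrophile, and it reacts to 61.8 %, with 12.3 mM of leaving group.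

The runs are simulated with constants of no real substance, and the scatter is random.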